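Readings and results come from a simulation with constants of no real substance.

How much target and dormant form stand in the flask after 25 h, and how much dissolved gas?

- the dormant form in the flask at 25 h, as a percentage of the starting material charged
- the target in the flask at 25 h, as a percentage of the starting material charged
- concentration of dissolved gas at 25 h, in M

all flasks: gas phase 200 mM (held)
- south-east: starting material 1.4 M; catalyst 50 mM; run made earlier
- north-west: starting material 2.2 M; catalyst 50 mM; run made earlier
- north: starting material 1 M; catalyst 25 mM; run made earlier
- flask: starting material 1.0 M; catalyst 50 mM; time 25 h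

| run | time / h | dormant form / % | target / % | starting material / % |
|---|---|---|---|---|
| south-east | 1.00 | 86 | 5 | 7 |
| south-east | 3.00 | 82 | 13 | 5 |
| south-east | 6.00 | 73 | 24 | 7 |
| south-east | 8.00 | 62 | 32 | 7 |
| south-east | 12.0 | 51 | 43 | 2 |
| south-east | 15.0 | 51 | 50 | 1 |
| south-east | 20.0 | 34 | 62 | 6 |
| north-west | 1.00 | 89 | 3 | 11 |
| north-west | 3.00 | 80 | 14 | 3 |
| north-west | 6.00 | 73 | 20 | 5 |
| north-west | 8.00 | 64 | 30 | 4 |
| north-west | 12.0 | 55 | 41 | 5 |
| north-west | 15.0 | 48 | 47 | 7 |
| north-west | 20.0 | 39 | 56 | 2 |
| north | 1.50 | 89 | 3 | 10 |
| north | 3.00 | 86 | 7 | 9 |
| north | 6.00 | 78 | 15 | 8 |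
| north | 10.0 | 73 | 21 | 7 |
| north | 20.0 | 55 | 40 | 6 |

(scatter of a reading: 2 percentage points)

- at the start none of the gas is dissolved
- what may be going on: gas phase <-> dissolved gas; starting material + dissolved gas + catalyst -> catalyst + target; target -> over-reaction product; starting material <-> dormant form; 2 dissolved gas -> homo dimer

We reckon with what is left, not with what is made. In the first instants no gas is dissolved and starting material passes into dormant form. By 1.00 h the south-east run already shows 86% dormant form against 7% starting material. So we count the two together as one pool.

In the middle the pool shrinks slowly. At 20.0 h the south-east run keeps 40.0% of its charge and the north-west run 41.0%, from 1.4 M and 2.2 M. The fraction left barely follows the charge, so we treat the pool as pseudo-first-order. The north run has half the catalyst of the south-east run. Its pool falls at 0.0247 h⁻¹, the south-east pool at 0.0458 h⁻¹. These two runs also differ in charge, but the charge barely moved the fraction left between the south-east and north-west runs, so we take the rate as proportional to catalyst.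

The north run has the flask's charge of starting material, and it gives κ = 0.989 L mol⁻¹ h⁻¹. We call κ the pool constant: the logarithm of one over the fraction left, divided by catalyst concentration and time. It is a reading and carries the scatter.

For the end, we reckon the fraction left in the flask as exp(−κ·c·t), with c the catalyst concentration and t the time, which gives 29.1%. We let target take the rest, 70.9%. The north run's last reading puts 90.2% of the pool as dormant form, so we expect 26.2% dormant form. No run measured dissolved gas, so we say just that it lies below the saturation of 200 mM.

The forecast gives 27% dormant form and 69% target, a little apart from our two figures, and 0.08 M dissolved gas, where we gave no figure. Of the gas it says: “Dissolved gas is not identifiable from these data”.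

The flask gives 27.2% dormant form, 70.6% target and 0.117 M dissolved gas.

    gas phase ⇌ dissolved gas, rate k1*(csat - [dissolved gas]) (kL = 1.62 h⁻¹)
    starting material + dissolved gas + catalyst → catalyst + target (k = 132 L² mol⁻² h⁻¹)
    target → over-reaction product (k = 2.32 × 10⁻⁴ h⁻¹)
    starting material ⇌ dormant form (K = 13.0, k = 7.58 h⁻¹)
    2 dissolved gas → homo dimer (k = 4.36 L mol⁻¹ h⁻¹)

In the flask the dissolved gas stands at 1.46 times the forecast's value, and at 25 h the step to homo dimer uses it 8.1 times as fast as the step to target. The flask's pool of 29.1% gives κ = 0.987 L mol⁻¹ h⁻¹. For a neighbour flask with 0.013 M catalyst, otherwise the same and stopped at the same time, our κ from the north run leaves 72.5% of the charge in the pool. That neighbour flask holds 70.2% in its pool.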